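Turning over the whole substrate charge is impossible in these flasks, since the partner charged is 0.600 of the substrate charge and each substrate lost takes at least one partner with it.

    partner + target → over-reaction product (k1 = 71 L mol⁻¹ h⁻¹)
    partner + protic impurity → quenched reagent (k2 = 2.0 L mol⁻¹ h⁻¹)
    substrate + partner ⇌ target + released group (K3 = 0.37, k3 = 8.0 L mol⁻¹ h⁻¹)

all flasks: substrate 22 mM; partner 13.2 mM; time 15 h
- south: protic impurity 11.0 mM
- south-west: protic impurity 99.0 mM
- east: protic impurity 33.0 mM

1. which of these there is most of at the end, counted by the substrate in it, south (over-reaction product / substrate / target)
2. which of these there is most of at the end, counted by the substrate in it, south-west (over-reaction product / substrate / target)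
3. which of these there is most of at the end, counted by the substrate in it, east (over-reaction product / substrate / target)
4. the largest of these amounts at the end, in percent of the substrate charged, south
5. the largest of these amounts at the end, in percent of the substrate charged, south-west
6. the largest of these amounts at the end, in percent of the substrate charged, east

**What does one lost substrate cost?** Counting everything as fractions of the substrate charge, with x lost and a left, the partner is the limiting reagent. In south, target made has a half-life of 0.74 h against the over-reaction at partner as charged, about ten times shorter than the 6.6 h of substrate by the forward exchange, so I take it that target hardly accumulates and each lost substrate costs two partners.

**And the impurity?** Holding the impurity at its charge, the quench takes partner at h/a times the forward exchange rate, where h is the impurity rate term over the substrate rate term at the charge, 0.125 in south. Dividing the two rates makes partner a function of substrate alone, and integrating until the partner is spent gives r = 2x − h·ln a, with r the partner charge. For small x the logarithm term is close to hx, so x = r/(2 + h), and the sum 2 + h is the partner price, the partner spent per substrate lost: 2.12 in south, 3.12 in south-west and 2.38 in east. I therefore commit to substrate left at 71.7% in south, 80.8% in south-west and 74.8% in east.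

**Where is that weak?** It assumes the partner is spent and it leaves out the way back of the exchange, whose equilibrium constant is 0.37. At the charges of south, partner has a starting half-life of 3.50 h against exchange and quench together, so 15 h is 4.29 such half-lives, and the over-reaction, which has no target to act on at the start, comes on top of these two once target is there. Any partner unspent leaves substrate above my figures, while target not yet over-reacted has cost one partner and not two and so leaves substrate below them, which makes those two the readings to watch.

The forecast puts substrate first in south at 72%, substrate in south-west at 81% and substrate in east at 75%, holding that “unreacted substrate stays the largest pool at every site”.

The flasks give substrate at 72.7% in south, substrate at 83.0% in south-west and substrate at 76.2% in east.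

In south, 6.8% of the partner remains at 15.0 h, and partner spent per substrate lost reads 2.05 against the price of 2.12. The neighbour of south charged with 22 mM of partner, 1.00 equiv, has the same price, which leaves 52.9% of its substrate by the reckoning. That neighbour ends with 56.8% substrate, 40.2% over-reaction product and 2.97% target, and with 8.0% of its partner unspent its reading of the price is 2.13.

The numbers of this flask were set for the occasion; the result is computed.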